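The tridepside is cut at its two aryl ester bonds into the ring A acid, a ring B aldehyde and ring C, and the route rests on making ring C from a 4-pyranone. Ring C carries its carboxyl on C1'', oxygens on C2'' and C4'' and a methyl on C6'', the pattern of a 3,5,7-trioxooctanoate folded so that C1'' bonds to C6''. The key step lets hydroxide open (6-methyl-4-oxo-4H-pyran-2-yl)acetic acid to that chain, which closes by aldol and aromatises in the same flask. The precursor is kept as the free acid: hydroxide would hydrolyse an ester first, and a carboxylate cannot undergo Claisen closure.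

Key step: step 2

Remark: the target has no stereocentre; locants are unprimed for ring A, primed for ring B and doubly primed for ring C, C1 being the carbonyl-bearing carbon of each ring; compounds 1, 8 and 15 are taken as purchasable.

Step 1
Reactants: 1 2,6-dimethyl-4H-pyran-4-one
Product: 3 (6-methyl-4-oxo-4H-pyran-2-yl)acetic acid, via lithium dienolate 2 (not isolated)
Conditions: LiN(i-Pr)2 (1.1 equiv), THF, −78 °C; transfer onto excess solid CO2 in THF, −78 → 0 °C; HCl (aq) to pH 2, 0 °C; evaporate below 25 °C
Reagents that add atoms: carbon dioxide, O=C=O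
Why: LiN(i-Pr)2 removes a proton from one of the two equivalent methyl groups to give the delocalised dienolate 2, and this lateral (vinylogous enolate) lithiation followed by carboxylation at the exocyclic carbon, run by inverse addition to a large excess of CO2, should give the acid without proton exchange between 2 and the product.

Step 2
Reactants: 3 (6-methyl-4-oxo-4H-pyran-2-yl)acetic acid
Product: 6 2,4-dihydroxy-6-methylbenzoic acid, via triketo acid 4 (not isolated), via cyclic aldol adduct 5 (not isolated)
Conditions: KOH (2 M aq, 6 equiv), N2, rt, then 50 °C until the pyranone is consumed; HCl (aq) to pH 2, 0 °C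
Reagents that add atoms: water, O
Why: Hydroxide adds conjugately to C6 (or C2) of the pyranone, a vinylogous ester, and retro-oxa-Michael ring opening gives the polyanion of triketo acid 4, in which C2, lying between the carboxylate and the C3 ketone, adds as its enolate to the C7 methyl ketone; E1cB loss of water from adduct 5 and enolisation then deliver ring C as its phenoxide, so that the water taken up is given back. The closest known reaction type is the base-induced conversion of 4-pyranones and of their open 1,3,5-triketone forms into resorcinols, in particular the aldol cyclisation of 3,5,7-triketo acids to 2,4-dihydroxybenzoic acids. The one ring is closed in a 6-(enolexo)-exo-trig aldol addition that forms the C1''–C6'' bond (chain C2–C7). No stereocentre has to be controlled, because both centres of 5 vanish on aromatisation. The selectivity needed is C2-to-C7 closure over aldol from the C8 methyl onto C3 and over Claisen closure of C6 onto C1; the substrate secures it because C2 is far more acidic than C8 and because a carboxylate is no acyl acceptor, so the path to an acylphloroglucinol is closed. The free acid also leaves the CH2 group un-ionised in base, so the pyranone stays neutral and open to hydroxide, and aromatisation makes the sequence irreversible.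

Step 3
Reactants: 6 2,4-dihydroxy-6-methylbenzoic acid
Product: 7 benzyl 2,4-dihydroxy-6-methylbenzoate
Conditions: BnBr (1.05 equiv), KHCO3 (1.2 equiv), DMF, rt
Reagents that add atoms: benzyl bromide, BrCc1ccccc1
Why: Hydrogencarbonate ionises only the carboxylic acid, so SN2 O-alkylation of the carboxylate by benzyl bromide should give the benzyl ester and leave both phenols free.

Step 4
Reactants: 8 5-methylbenzene-1,2,3-triol
Product: 9 1,2,3-tris(benzyloxy)-5-methylbenzene
Conditions: BnBr (3.5 equiv), K2CO3 (4.5 equiv), DMF, N2, 60 °C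
Reagents that add atoms: benzyl bromide, BrCc1ccccc1
Why: Exhaustive Williamson etherification of the three phenoxides with excess benzyl bromide should go to completion, air being excluded because pyrogallol-type anions oxidise readily.

Step 5
Reactants: 9 1,2,3-tris(benzyloxy)-5-methylbenzene
Product: 11 2,3,4-tris(benzyloxy)-6-methylbenzaldehyde, via aryl iminium chloride 10 (not isolated)
Conditions: POCl3 (1.5 equiv), DMF, 0 → 70 °C; then ice/H2O, rt
Reagents that add atoms: N,N-dimethylformamide, CN(C)C=O; water, O
Why: In this Vilsmeier–Haack formylation the two open positions of symmetric 9 are equivalent, each ortho to one benzyloxy group and para to another, so the chloroiminium electrophile can give only iminium salt 10, which water hydrolyses to the aldehyde.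

Step 6
Reactants: 11 2,3,4-tris(benzyloxy)-6-methylbenzaldehyde
Product: 12 3,4-bis(benzyloxy)-2-hydroxy-6-methylbenzaldehyde
Conditions: MgBr2·OEt2 (1.5 equiv), toluene/Et2O, reflux; then HCl (1 M aq)
Reagents that add atoms: none
Why: MgBr2 chelates between the formyl oxygen and the neighbouring C2 benzyloxy oxygen, so only that benzyl carbon is opened to SN2 attack by bromide, a chelation-controlled ortho-selective debenzylation that the C3 and C4 ethers cannot undergo.

Step 7
Reactants: 12 3,4-bis(benzyloxy)-2-hydroxy-6-methylbenzaldehyde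
Product: 13 3,4-bis(benzyloxy)-2-methoxy-6-methylbenzaldehyde
Conditions: MeI (3 equiv), K2CO3 (2 equiv), DMF, 40 °C
Reagents that add atoms: iodomethane, CI
Why: Williamson O-methylation of the single free phenol should be clean, since carbonate in DMF breaks the hydrogen bond to the formyl group and no other nucleophilic site is present.

Step 8
Reactants: 13 3,4-bis(benzyloxy)-2-methoxy-6-methylbenzaldehyde
Product: 14 3,4-bis(benzyloxy)-2-methoxy-6-methylbenzoic acid
Conditions: NaClO2 (2 equiv), NaH2PO4 (2 equiv), 2-methyl-2-butene (10 equiv), t-BuOH/THF/H2O, 0 °C → rt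
Reagents that add atoms: sodium chlorite, [Na+].[O-]Cl=O
Why: Pinnick oxidation converts the hindered aryl aldehyde into the acid under mildly acidic conditions that spare the benzyl ethers, 2-methyl-2-butene removing the HOCl that could chlorinate the electron-rich ring.

Step 9
Reactants: 14 3,4-bis(benzyloxy)-2-methoxy-6-methylbenzoic acid; 15 2,4-dihydroxy-6-methylbenzaldehyde
Product: 17 4-formyl-3-hydroxy-5-methylphenyl 3,4-bis(benzyloxy)-2-methoxy-6-methylbenzoate, via mixed trifluoroacetic anhydride 16 (not isolated)
Conditions: (CF3CO)2O (1.5 equiv), toluene, 0 °C → rt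
Reagents that add atoms: none
Why: Trifluoroacetic anhydride turns the hindered, electron-rich acid into mixed anhydride 16, an acylium-like donor that esterifies the free C4 hydroxyl of 15 while the C2 hydroxyl stays locked in its hydrogen bond to the formyl group (depside esterification through a mixed anhydride).

Step 10
Reactants: 17 4-formyl-3-hydroxy-5-methylphenyl 3,4-bis(benzyloxy)-2-methoxy-6-methylbenzoate
Product: 18 4-{[3,4-bis(benzyloxy)-2-methoxy-6-methylbenzoyl]oxy}-2-hydroxy-6-methylbenzoic acid
Conditions: NaClO2 (3 equiv), NaH2PO4 (3 equiv), 2-methyl-2-butene (20 equiv), t-BuOH/THF/H2O, rt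
Reagents that add atoms: sodium chlorite, [Na+].[O-]Cl=O
Why: Pinnick oxidation near pH 4 raises the formyl group of ring B to the carboxyl level without touching the aryl ester or the benzyl ethers, the large excess of alkene scavenger keeping HOCl away from the phenolic ring.

Step 11
Reactants: 18 4-{[3,4-bis(benzyloxy)-2-methoxy-6-methylbenzoyl]oxy}-2-hydroxy-6-methylbenzoic acid; 7 benzyl 2,4-dihydroxy-6-methylbenzoate
Product: 20 benzyl 4-[(4-{[3,4-bis(benzyloxy)-2-methoxy-6-methylbenzoyl]oxy}-2-hydroxy-6-methylbenzoyl)oxy]-2-hydroxy-6-methylbenzoate, via mixed trifluoroacetic anhydride 19 (not isolated)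
Conditions: (CF3CO)2O (1.5 equiv), toluene, 0 °C → rt
Reagents that add atoms: none
Why: Mixed-anhydride activation of 18 and acylation of 7 should occur at the C4'' hydroxyl only, because the C2' and C2'' hydroxyls are each tied up in a hydrogen bond to their ortho carbonyl group, a second depside esterification of the type used in step 9.

Step 12
Reactants: 20 benzyl 4-[(4-{[3,4-bis(benzyloxy)-2-methoxy-6-methylbenzoyl]oxy}-2-hydroxy-6-methylbenzoyl)oxy]-2-hydroxy-6-methylbenzoate
Product: 21 4-[(4-{[3,4-dihydroxy-2-methoxy-6-methylbenzoyl]oxy}-2-hydroxy-6-methylbenzoyl)oxy]-2-hydroxy-6-methylbenzoic acid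
Conditions: H2 (1 atm), 10% Pd/C, EtOAc/THF, rt
Reagents that add atoms: none
Why: Catalytic hydrogenolysis over Pd/C cleaves the two benzyl ethers on ring A and the benzyl ester on ring C in one operation, while the two aryl ester links, the methyl ether and the arenes are inert under these neutral conditions.

Compound list
1 | 2,6-dimethyl-4H-pyran-4-one | CC1=CC(=O)C=C(C)O1 | starting material
2 | lithium 2-methyl-6-methylidene-6H-pyran-4-olate (lithium dienolate, not isolated) | [Li+].[O-]C1=CC(=C)OC(C)=C1 | intermediate
3 | (6-methyl-4-oxo-4H-pyran-2-yl)acetic acid | CC1=CC(=O)C=C(CC(=O)O)O1 | intermediate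
4 | 3,5,7-trioxooctanoic acid (triketo acid, present as its potassium salt, not isolated) | CC(=O)CC(=O)CC(=O)CC(=O)O | intermediate
5 | 6-hydroxy-6-methyl-2,4-dioxocyclohexane-1-carboxylic acid (cyclic aldol adduct, mixture of stereoisomers, not isolated) | CC1(O)CC(=O)CC(=O)C1C(=O)O | intermediate
6 | 2,4-dihydroxy-6-methylbenzoic acid | Cc1cc(O)cc(O)c1C(=O)O | intermediate
7 | benzyl 2,4-dihydroxy-6-methylbenzoate | Cc1cc(O)cc(O)c1C(=O)OCc1ccccc1 | intermediate
8 | 5-methylbenzene-1,2,3-triol | Cc1cc(O)c(O)c(O)c1 | starting material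
9 | 1,2,3-tris(benzyloxy)-5-methylbenzene | Cc1cc(OCc2ccccc2)c(OCc2ccccc2)c(OCc2ccccc2)c1 | intermediate
10 | N,N-dimethyl-1-[2,3,4-tris(benzyloxy)-6-methylphenyl]methaniminium chloride (aryl iminium chloride, not isolated) | C[N+](C)=Cc1c(C)cc(OCc2ccccc2)c(OCc2ccccc2)c1OCc1ccccc1.[Cl-] | intermediate
11 | 2,3,4-tris(benzyloxy)-6-methylbenzaldehyde | Cc1cc(OCc2ccccc2)c(OCc2ccccc2)c(OCc2ccccc2)c1C=O | intermediate
12 | 3,4-bis(benzyloxy)-2-hydroxy-6-methylbenzaldehyde | Cc1cc(OCc2ccccc2)c(OCc2ccccc2)c(O)c1C=O | intermediate
13 | 3,4-bis(benzyloxy)-2-methoxy-6-methylbenzaldehyde | COc1c(OCc2ccccc2)c(OCc2ccccc2)cc(C)c1C=O | intermediate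
14 | 3,4-bis(benzyloxy)-2-methoxy-6-methylbenzoic acid | COc1c(OCc2ccccc2)c(OCc2ccccc2)cc(C)c1C(=O)O | intermediate
15 | 2,4-dihydroxy-6-methylbenzaldehyde | Cc1cc(O)cc(O)c1C=O | starting material
16 | 3,4-bis(benzyloxy)-2-methoxy-6-methylbenzoic trifluoroacetic anhydride (not isolated) | COc1c(OCc2ccccc2)c(OCc2ccccc2)cc(C)c1C(=O)OC(=O)C(F)(F)F | intermediate
17 | 4-formyl-3-hydroxy-5-methylphenyl 3,4-bis(benzyloxy)-2-methoxy-6-methylbenzoate | COc1c(OCc2ccccc2)c(OCc2ccccc2)cc(C)c1C(=O)Oc1cc(C)c(C=O)c(O)c1 | intermediate
18 | 4-{[3,4-bis(benzyloxy)-2-methoxy-6-methylbenzoyl]oxy}-2-hydroxy-6-methylbenzoic acid | COc1c(OCc2ccccc2)c(OCc2ccccc2)cc(C)c1C(=O)Oc1cc(C)c(C(=O)O)c(O)c1 | intermediate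
19 | 4-{[3,4-bis(benzyloxy)-2-methoxy-6-methylbenzoyl]oxy}-2-hydroxy-6-methylbenzoic trifluoroacetic anhydride (not isolated) | COc1c(OCc2ccccc2)c(OCc2ccccc2)cc(C)c1C(=O)Oc1cc(C)c(C(=O)OC(=O)C(F)(F)F)c(O)c1 | intermediate
20 | benzyl 4-[(4-{[3,4-bis(benzyloxy)-2-methoxy-6-methylbenzoyl]oxy}-2-hydroxy-6-methylbenzoyl)oxy]-2-hydroxy-6-methylbenzoate | COc1c(OCc2ccccc2)c(OCc2ccccc2)cc(C)c1C(=O)Oc1cc(C)c(C(=O)Oc2cc(C)c(C(=O)OCc3ccccc3)c(O)c2)c(O)c1 | intermediate
21 | 4-[(4-{[3,4-dihydroxy-2-methoxy-6-methylbenzoyl]oxy}-2-hydroxy-6-methylbenzoyl)oxy]-2-hydroxy-6-methylbenzoic acid | COc1c(O)c(O)cc(C)c1C(=O)Oc1cc(C)c(C(=O)Oc2cc(C)c(C(=O)O)c(O)c2)c(O)c1 | target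

Total step count: 12. Longest linear sequence: 9 steps (steps 4 to 12, from 8); the ring C branch (steps 1 to 3) joins at step 11.

Steps most likely to fail

First, step 2. The hydroxide addition that opens the pyranone may be slow, and the open-chain polyanion may fragment by retro-Claisen cleavage or lose CO2 before it cyclises. The fallback separates ring opening from ring closure. Setting out from 1, aqueous Ba(OH)2 opens the ring to heptane-2,4,6-trione F1. Its trianion (LiN(i-Pr)2, 3 equiv, THF) is carboxylated at a terminal carbon with CO2 to give triketo acid 4, this time isolated in the cold. Acid 4 is then cyclised in buffered water near pH 5 to 6 at rt, where aldol closure and dehydration should proceed without strong base. The route is rejoined at 6.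

Second, step 1. Proton exchange between dienolate 2 and the carboxylate product may lower conversion, and acid 3 may lose CO2 during acidic isolation. In the fallback, setting out from 1, deprotonation with LiN(SiMe3)2 (2.1 equiv, THF, −78 °C) and C-acylation with benzyl chloroformate give benzyl (6-methyl-4-oxo-4H-pyran-2-yl)acetate F2, a neutral ester that can be chromatographed and stored. F2 is placed directly in the aqueous KOH of step 2, where saponification gives the potassium salt of 3 in the flask. The route is thus rejoined at 3 without isolation of the free acid.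

Third, step 11. The mixed anhydride of a salicylic-type acid may acylate a hydrogen-bonded hydroxyl of a second molecule (self-condensation), or esterification of the two hindered partners may stall at the aryl trifluoroacetate stage. The fallback takes the free 2'-hydroxyl out of play, which also removes the free phenol from the oxidation of step 10.
- Setting out from 17, O-benzylation (BnBr, K2CO3, DMF) gives 3-(benzyloxy)-4-formyl-5-methylphenyl 3,4-bis(benzyloxy)-2-methoxy-6-methylbenzoate F3.
- Pinnick oxidation gives 2-(benzyloxy)-4-{[3,4-bis(benzyloxy)-2-methoxy-6-methylbenzoyl]oxy}-6-methylbenzoic acid F4.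
- (COCl)2 with catalytic DMF in CH2Cl2 gives 2-(benzyloxy)-4-{[3,4-bis(benzyloxy)-2-methoxy-6-methylbenzoyl]oxy}-6-methylbenzoyl chloride F5.
- F5 acylates the C4'' hydroxyl of 7 (Et3N, catalytic DMAP, CH2Cl2) to give benzyl 4-[(2-(benzyloxy)-4-{[3,4-bis(benzyloxy)-2-methoxy-6-methylbenzoyl]oxy}-6-methylbenzoyl)oxy]-2-hydroxy-6-methylbenzoate F6.
- Hydrogenolysis of F6 under the conditions of step 12 rejoins the route at 21.

Further compounds
F1 | step 2 | heptane-2,4,6-trione | CC(=O)CC(=O)CC(=O)C
F2 | step 1 | benzyl (6-methyl-4-oxo-4H-pyran-2-yl)acetate | CC1=CC(=O)C=C(CC(=O)OCc2ccccc2)O1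
F3 | step 11 | 3-(benzyloxy)-4-formyl-5-methylphenyl 3,4-bis(benzyloxy)-2-methoxy-6-methylbenzoate | COc1c(OCc2ccccc2)c(OCc2ccccc2)cc(C)c1C(=O)Oc1cc(C)c(C=O)c(OCc2ccccc2)c1
F4 | step 11 | 2-(benzyloxy)-4-{[3,4-bis(benzyloxy)-2-methoxy-6-methylbenzoyl]oxy}-6-methylbenzoic acid | COc1c(OCc2ccccc2)c(OCc2ccccc2)cc(C)c1C(=O)Oc1cc(C)c(C(=O)O)c(OCc2ccccc2)c1
F5 | step 11 | 2-(benzyloxy)-4-{[3,4-bis(benzyloxy)-2-methoxy-6-methylbenzoyl]oxy}-6-methylbenzoyl chloride | COc1c(OCc2ccccc2)c(OCc2ccccc2)cc(C)c1C(=O)Oc1cc(C)c(C(=O)Cl)c(OCc2ccccc2)c1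
F6 | step 11 | benzyl 4-[(2-(benzyloxy)-4-{[3,4-bis(benzyloxy)-2-methoxy-6-methylbenzoyl]oxy}-6-methylbenzoyl)oxy]-2-hydroxy-6-methylbenzoate | COc1c(OCc2ccccc2)c(OCc2ccccc2)cc(C)c1C(=O)Oc1cc(C)c(C(=O)Oc2cc(C)c(C(=O)OCc3ccccc3)c(O)c2)c(OCc2ccccc2)c1
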